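**Strategy.** In end B the ring oxygen links C8 (the O–CH) to the quaternary, methyl-bearing C5 across the C6=C7 alkene of the dihydrofuran. This 1,3-relationship is disconnected to a C7–C8 oxirane next to the C5=C6 alkene of a β-ionone ring. A copper-catalysed 1,3-oxygen shift then forms the O–C5 bond, the dihydrofuran ring and the C6=C7 alkene in one operation and relays the oxirane configuration to C5. Its precursor is the trans (7R,8S)-7,8-epoxy ketone of (3S)-silyloxy-β-ionone, made by catalytic asymmetric epoxidation. End A, whose C5'/C8' relation is cis, comes from a Sharpless-derived 5,6-epoxide by acid rearrangement; two phosphonate olefinations join both halves to a C10 dialdehyde.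

Key step: step 6

Assumption: carotenoid numbering is used (primes for end A); the ligand antipodes in steps 1, 5 and 10 follow the usual facial models for these catalyst classes, and the mirror-image ligand would be taken in any step where the model did not hold for this substrate.

**End B**

Step 1
Reactants: 1 ketoisophorone
Product: 2 (R)-4-hydroxy-2,6,6-trimethylcyclohex-2-en-1-one
Conditions: RuCl(p-cymene)[(R,R)-TsDPEN] (0.5 mol %), i-PrOH, rt
Reagents that add atoms: none
Why: Asymmetric transfer hydrogenation reduces the less hindered C4 carbonyl (the C1 carbonyl is shielded by the gem-dimethyl group), and with the sp2 carbon C3 in the aryl position of the usual model the (R,R) ligand should set the R carbinol centre that becomes C3 of end B.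

Step 2
Reactants: 2 (R)-4-hydroxy-2,6,6-trimethylcyclohex-2-en-1-one
Product: 3 (R)-4-(tert-butyldimethylsilyloxy)-2,6,6-trimethylcyclohex-2-en-1-one
Conditions: TBSCl, imidazole, DMF, rt
Reagents that add atoms: tert-butyldimethylsilyl chloride, CC(C)(C)[Si](C)(C)Cl
Why: Imidazole-promoted silylation masks the hydroxyl through the hydride, palladium, peroxide, copper and base steps until fluoride removes it at the end.

Step 3
Reactants: 3 (R)-4-(tert-butyldimethylsilyloxy)-2,6,6-trimethylcyclohex-2-en-1-one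
Product: 5 (S)-4-(tert-butyldimethylsilyloxy)-2,6,6-trimethylcyclohex-1-en-1-yl trifluoromethanesulfonate, via lithium enolate 4 (not isolated)
Conditions: LiBH(s-Bu)3, THF, −78 °C; then PhNTf2, −78 °C → rt
Reagents that add atoms: N-phenylbis(trifluoromethanesulfonimide), O=S(=O)(N(c1ccccc1)S(=O)(=O)C(F)(F)F)C(F)(F)F
Why: Reductive enol triflate formation: 1,4-hydride delivery to the β-unsubstituted enone, whose carbonyl is too hindered for 1,2-attack, gives the tetrasubstituted enolate regiospecifically and O-triflation traps it, the carbinol centre staying untouched (its descriptor becomes S only through the priority rules).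

Step 4
Reactants: 5 (S)-4-(tert-butyldimethylsilyloxy)-2,6,6-trimethylcyclohex-1-en-1-yl trifluoromethanesulfonate; 6 methyl vinyl ketone
Product: 7 (E)-4-[(S)-4-(tert-butyldimethylsilyloxy)-2,6,6-trimethylcyclohex-1-en-1-yl]but-3-en-2-one
Conditions: Pd(OAc)2 (5 mol %), PPh3, Et3N, DMF, 70 °C
Reagents that add atoms: methyl vinyl ketone 6, CC(=O)C=C
Why: Heck reaction of an alkenyl triflate with an enone: oxidative addition to zerovalent palladium, syn insertion and syn β-hydride elimination give the E dienone.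

Step 5
Reactants: 7 (E)-4-[(S)-4-(tert-butyldimethylsilyloxy)-2,6,6-trimethylcyclohex-1-en-1-yl]but-3-en-2-one; 8 tert-butyl hydroperoxide
Product: 9 1-{(2S,3R)-3-[(S)-4-(tert-butyldimethylsilyloxy)-2,6,6-trimethylcyclohex-1-en-1-yl]oxiran-2-yl}ethan-1-one (trans-7,8-epoxide; 3S,7R,8S)
Conditions: La(O-i-Pr)3 (10 mol %), (R)-BINOL, Ph3As=O, t-BuOOH (decane), 4 Å MS, THF, rt
Reagents that add atoms: tert-butyl hydroperoxide 8, CC(C)(C)OO
Why: Lanthanum–BINOL-catalysed nucleophilic epoxidation (asymmetric Weitz–Scheffer type) of an E enone: the La-bound peroxide adds to C7 and the enolate closes the trans oxirane, the (R)-BINOL complex, not the remote C3 centre, selecting the face that gives 7R,8S as it does for β-aryl methyl enones.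

Step 6
Reactants: 9 1-{(2S,3R)-3-[(S)-4-(tert-butyldimethylsilyloxy)-2,6,6-trimethylcyclohex-1-en-1-yl]oxiran-2-yl}ethan-1-one
Product: 10 1-[(2S,6R,7aS)-6-(tert-butyldimethylsilyloxy)-4,4,7a-trimethyl-2,4,5,6,7,7a-hexahydro-1-benzofuran-2-yl]ethan-1-one (3R,5S,8S)
Conditions: Cu(CF3COCHCOCF3)2 (5 mol %), toluene, 110 °C
Reagents that add atoms: none
Why: Proposed new method: the divalent copper complex acts as a Lewis acid on the oxirane oxygen, the C7–O bond (allylic to the tetrasubstituted C5=C6 alkene) ionizes to a tight allyl cation/copper alkoxide pair, and the oxygen, still bonded to C8, collapses onto C5 while the alkene moves to C6=C7. The closest known reaction type is the Cu(CF3COCHCOCF3)2-catalysed ring expansion of vinyl oxiranes to 2,5-dihydrofurans, which has not been shown for a tetrasubstituted vinyl group or for an α,β-epoxy ketone. The dihydrofuran ring closes in a formal 5-endo-trig mode (oxygen onto C5 of the C5=C6 bond), feasible because it is the collapse of an ion pair (an intramolecular SN2'-type 1,3-shift) and not an addition to an isolated alkene. The new stereocentre C5 is controlled by C7: in the reactive rotamer C8 lies on the side of the C5 methyl and H7 faces the gem-dimethyl carbon, the oxygen leaves and returns on the same face of the allyl unit, so the 7R,8S trans oxirane gives 5S with the acetyl group trans to the C5 methyl, while C8 is not touched and the remote C3 silyl ether has no say. The step needs C7–O over C8–O cleavage and ring closure over 1,2-acyl shift, enolization or free-cation scrambling; the electron-poor acetyl group disfavours ionization at C8, the alkene makes C5 a tertiary cation terminus, and a non-polar solvent keeps the ion pair tight.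

Step 7
Reactants: 10 1-[(2S,6R,7aS)-6-(tert-butyldimethylsilyloxy)-4,4,7a-trimethyl-2,4,5,6,7,7a-hexahydro-1-benzofuran-2-yl]ethan-1-one; 11 vinylmagnesium bromide
Product: 12 2-[(2S,6R,7aS)-6-(tert-butyldimethylsilyloxy)-4,4,7a-trimethyl-2,4,5,6,7,7a-hexahydro-1-benzofuran-2-yl]but-3-en-2-ol (both C9 epimers)
Conditions: CH2=CHMgBr, CeCl3, THF, −78 °C
Reagents that add atoms: vinylmagnesium bromide 11, C=C[Mg]Br
Why: 1,2-Addition of a vinylcerium reagent to the ketone: the weakly basic organocerium should add at −78 °C faster than it enolizes the C8–H that is both α to the carbonyl and allylic, so C8 is kept, and the new carbinol centre (C9, both epimers) is erased in step 8.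

Step 8
Reactants: 12 2-[(2S,6R,7aS)-6-(tert-butyldimethylsilyloxy)-4,4,7a-trimethyl-2,4,5,6,7,7a-hexahydro-1-benzofuran-2-yl]but-3-en-2-ol
Product: 14 diethyl {(2E)-3-[(2S,6R,7aS)-6-(tert-butyldimethylsilyloxy)-4,4,7a-trimethyl-2,4,5,6,7,7a-hexahydro-1-benzofuran-2-yl]but-2-en-1-yl}phosphonate, via allyl diethyl phosphite 13 (not isolated)
Conditions: ClP(OEt)2, Et3N, toluene, 0 °C; filter; then 110 °C
Reagents that add atoms: diethyl chlorophosphite, CCOP(Cl)OCC
Why: O-Phosphitylation of the tertiary allylic alcohol and thermal [2,3]-sigmatropic phosphite-to-phosphonate rearrangement move phosphorus to C11 and create the C9=C10 alkene, mainly E because the branched C8 substituent prefers the pseudo-equatorial site of the five-membered transition state; any 9Z isomer is removed by chromatography.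

**End A**

Step 9
Reactants: 15 β-cyclocitral
Product: 16 β-cyclogeraniol, (2,6,6-trimethylcyclohex-1-en-1-yl)methanol
Conditions: NaBH4, MeOH, 0 °C
Reagents that add atoms: none
Why: Borohydride 1,2-reduction of the hindered enal gives the allylic alcohol needed for a directed epoxidation.

Step 10
Reactants: 16 β-cyclogeraniol; 8 tert-butyl hydroperoxide
Product: 17 [(1R,6R)-2,2,6-trimethyl-7-oxabicyclo[4.1.0]heptan-1-yl]methanol
Conditions: Ti(O-i-Pr)4, D-(−)-diethyl tartrate, t-BuOOH, 4 Å MS, CH2Cl2, −20 °C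
Reagents that add atoms: tert-butyl hydroperoxide 8, CC(C)(C)OO
Why: Sharpless asymmetric epoxidation of a tetrasubstituted allylic alcohol: the titanium tartrate delivers oxygen to the ring alkene from the face dictated by D-(−)-tartrate, which should set the 1R,6R oxirane (5R in carotenoid numbering).

Step 11
Reactants: 17 [(1R,6R)-2,2,6-trimethyl-7-oxabicyclo[4.1.0]heptan-1-yl]methanol
Product: 18 (1S,6R)-2,2,6-trimethyl-7-oxabicyclo[4.1.0]heptane-1-carbaldehyde
Conditions: Dess–Martin periodinane, pyridine, CH2Cl2, 0 °C → rt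
Reagents that add atoms: none
Why: Dess–Martin oxidation under buffered conditions gives the non-enolizable epoxy aldehyde without opening the acid-sensitive oxirane (same configuration, descriptor changed by the priority rules).

Step 12
Reactants: 18 (1S,6R)-2,2,6-trimethyl-7-oxabicyclo[4.1.0]heptane-1-carbaldehyde; 19 dimethyl (2-oxopropyl)phosphonate
Product: 20 (E)-4-[(1S,6R)-2,2,6-trimethyl-7-oxabicyclo[4.1.0]heptan-1-yl]but-3-en-2-one, (5R,6S)-5,6-epoxy-5,6-dihydro-β-ionone
Conditions: NaH, THF, 0 → 40 °C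
Reagents that add atoms: dimethyl (2-oxopropyl)phosphonate 19, COP(=O)(CC(C)=O)OC
Why: Horner–Wadsworth–Emmons olefination with a β-keto phosphonate anion gives the E enone; the aldehyde has no α-hydrogen and the oxirane is inert to the base.

Step 13
Reactants: 20 (5R,6S)-5,6-epoxy-5,6-dihydro-β-ionone; 11 vinylmagnesium bromide
Product: 21 (1E)-3-methyl-1-[(1S,6R)-2,2,6-trimethyl-7-oxabicyclo[4.1.0]heptan-1-yl]penta-1,4-dien-3-ol (both C9' epimers)
Conditions: CH2=CHMgBr, THF, −78 → 0 °C
Reagents that add atoms: vinylmagnesium bromide 11, C=C[Mg]Br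
Why: Grignard 1,2-addition to the enone carbonyl, the usual course for vinylmagnesium halides with ionones, gives the tertiary vinyl carbinol (epimers that converge in step 14) and leaves the hindered oxirane intact.

Step 14
Reactants: 21 (1E)-3-methyl-1-[(1S,6R)-2,2,6-trimethyl-7-oxabicyclo[4.1.0]heptan-1-yl]penta-1,4-dien-3-ol
Product: 23 diethyl {(2E,4E)-3-methyl-5-[(1S,6R)-2,2,6-trimethyl-7-oxabicyclo[4.1.0]heptan-1-yl]penta-2,4-dien-1-yl}phosphonate, via allyl diethyl phosphite 22 (not isolated)
Conditions: ClP(OEt)2, Et3N, toluene, 0 °C; filter; then 110 °C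
Reagents that add atoms: diethyl chlorophosphite, CCOP(Cl)OCC
Why: As in step 8, phosphite formation and [2,3]-sigmatropic rearrangement give the primary dienyl phosphonate with the new C9'=C10' alkene mainly E; the oxirane should survive the neutral, aprotic conditions.

Step 15
Reactants: 23 diethyl {(2E,4E)-3-methyl-5-[(1S,6R)-2,2,6-trimethyl-7-oxabicyclo[4.1.0]heptan-1-yl]penta-2,4-dien-1-yl}phosphonate
Product: 24 diethyl {(2E)-3-[(2S,7aR)-4,4,7a-trimethyl-2,4,5,6,7,7a-hexahydro-1-benzofuran-2-yl]but-2-en-1-yl}phosphonate (5'R,8'S; C9' cis to the C5' methyl)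
Conditions: HCl (cat.), CHCl3, 0 °C → rt; chromatographic separation of the C8' epimers
Reagents that add atoms: none
Why: Acid-catalysed epoxide-to-furanoid rearrangement of a 5,6-epoxy-7-ene: protonation opens the C6'–O bond to a pentadienyl cation and the oxygen, which never leaves C5' (5'R kept), closes on C8'; both C8' epimers are expected and should interconvert through the cation, so the cis (8'S) epimer is isolated and the 8'R epimer is resubmitted.

**Assembly**

Step 16
Reactants: 24 diethyl {(2E)-3-[(2S,7aR)-4,4,7a-trimethyl-2,4,5,6,7,7a-hexahydro-1-benzofuran-2-yl]but-2-en-1-yl}phosphonate; 25 (2E,4E,6E)-2,7-dimethylocta-2,4,6-trienedial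
Product: 26 (2E,4E,6E,8E,10E)-2,7-dimethyl-11-[(2S,7aR)-4,4,7a-trimethyl-2,4,5,6,7,7a-hexahydro-1-benzofuran-2-yl]dodeca-2,4,6,8,10-pentaenal
Conditions: KOt-Bu, THF, −40 °C; anion added to 25 (3 equiv), → 0 °C, dark
Reagents that add atoms: (2E,4E,6E)-2,7-dimethylocta-2,4,6-trienedial 25, O=C/C(C)=C/C=C/C=C(C)/C=O
Why: Horner–Wadsworth–Emmons olefination of the allylic phosphonate anion with an enal forms the C11'=C12' alkene E, and slow addition to excess dialdehyde limits the reaction to one aldehyde because the product polyenal is less electrophilic.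

Step 17
Reactants: 14 diethyl {(2E)-3-[(2S,6R,7aS)-6-(tert-butyldimethylsilyloxy)-4,4,7a-trimethyl-2,4,5,6,7,7a-hexahydro-1-benzofuran-2-yl]but-2-en-1-yl}phosphonate; 26 the C25 furanoid pentaenal
Product: 27 3-O-tert-butyldimethylsilyl ether of the target
Conditions: KOt-Bu, THF, −40 → 0 °C, dark
Reagents that add atoms: none
Why: Horner–Wadsworth–Emmons union of the two halves forms the C11=C12 alkene E and completes the polyene; low temperature favours olefination over any base-induced opening of the dihydrofurans.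

Step 18
Reactants: 27 3-O-tert-butyldimethylsilyl ether of the target
Product: 28 (all-E,3R,5S,8S,5'R,8'S)-5,8:5',8'-diepoxy-5,8,5',8'-tetrahydro-β,β-caroten-3-ol (target)
Conditions: Bu4NF, THF, 0 °C → rt, dark
Reagents that add atoms: none
Why: Fluoride-mediated desilylation frees the C3 hydroxyl under non-acidic conditions, which protect the acid-labile C8 and C8' centres and the polyene.

**Compound list**

1 | ketoisophorone (2,6,6-trimethylcyclohex-2-ene-1,4-dione) | CC1=CC(=O)CC(C)(C)C1=O | starting material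
2 | (R)-4-hydroxy-2,6,6-trimethylcyclohex-2-en-1-one | CC1=C[C@H](O)CC(C)(C)C1=O | intermediate
3 | (R)-4-(tert-butyldimethylsilyloxy)-2,6,6-trimethylcyclohex-2-en-1-one | CC1=C[C@H](O[Si](C)(C)C(C)(C)C)CC(C)(C)C1=O | intermediate
4 | lithium (S)-4-(tert-butyldimethylsilyloxy)-2,6,6-trimethylcyclohex-1-en-1-olate | [Li+].[O-]C1=C(C)C[C@H](O[Si](C)(C)C(C)(C)C)CC1(C)C | intermediate (not isolated)
5 | (S)-4-(tert-butyldimethylsilyloxy)-2,6,6-trimethylcyclohex-1-en-1-yl trifluoromethanesulfonate | FC(F)(F)S(=O)(=O)OC1=C(C)C[C@H](O[Si](C)(C)C(C)(C)C)CC1(C)C | intermediate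
6 | methyl vinyl ketone | CC(=O)C=C | starting material
7 | (E)-4-[(S)-4-(tert-butyldimethylsilyloxy)-2,6,6-trimethylcyclohex-1-en-1-yl]but-3-en-2-one | CC(=O)/C=C/C1=C(C)C[C@H](O[Si](C)(C)C(C)(C)C)CC1(C)C | intermediate
8 | tert-butyl hydroperoxide | CC(C)(C)OO | starting material
9 | 1-{(2S,3R)-3-[(S)-4-(tert-butyldimethylsilyloxy)-2,6,6-trimethylcyclohex-1-en-1-yl]oxiran-2-yl}ethan-1-one (key-step precursor) | CC(=O)[C@H]1O[C@@H]1C1=C(C)C[C@H](O[Si](C)(C)C(C)(C)C)CC1(C)C | intermediate
10 | 1-[(2S,6R,7aS)-6-(tert-butyldimethylsilyloxy)-4,4,7a-trimethyl-2,4,5,6,7,7a-hexahydro-1-benzofuran-2-yl]ethan-1-one (key-step product) | CC(=O)[C@@H]1C=C2C(C)(C)C[C@@H](O[Si](C)(C)C(C)(C)C)C[C@]2(C)O1 | intermediate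
11 | vinylmagnesium bromide | C=C[Mg]Br | starting material
12 | 2-[(2S,6R,7aS)-6-(tert-butyldimethylsilyloxy)-4,4,7a-trimethyl-2,4,5,6,7,7a-hexahydro-1-benzofuran-2-yl]but-3-en-2-ol (C9 epimers) | C=CC(C)(O)[C@@H]1C=C2C(C)(C)C[C@@H](O[Si](C)(C)C(C)(C)C)C[C@]2(C)O1 | intermediate
13 | diethyl phosphite ester of 12 | C=CC(C)(OP(OCC)OCC)[C@@H]1C=C2C(C)(C)C[C@@H](O[Si](C)(C)C(C)(C)C)C[C@]2(C)O1 | intermediate (not isolated)
14 | diethyl {(2E)-3-[(2S,6R,7aS)-6-(tert-butyldimethylsilyloxy)-4,4,7a-trimethyl-2,4,5,6,7,7a-hexahydro-1-benzofuran-2-yl]but-2-en-1-yl}phosphonate | CCOP(=O)(C/C=C(\C)[C@@H]1C=C2C(C)(C)C[C@@H](O[Si](C)(C)C(C)(C)C)C[C@]2(C)O1)OCC | intermediate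
15 | β-cyclocitral (2,6,6-trimethylcyclohex-1-ene-1-carbaldehyde) | CC1=C(C=O)C(C)(C)CCC1 | starting material
16 | β-cyclogeraniol | CC1=C(CO)C(C)(C)CCC1 | intermediate
17 | [(1R,6R)-2,2,6-trimethyl-7-oxabicyclo[4.1.0]heptan-1-yl]methanol | OC[C@@]12O[C@]1(C)CCCC2(C)C | intermediate
18 | (1S,6R)-2,2,6-trimethyl-7-oxabicyclo[4.1.0]heptane-1-carbaldehyde | O=C[C@@]12O[C@]1(C)CCCC2(C)C | intermediate
19 | dimethyl (2-oxopropyl)phosphonate | COP(=O)(CC(C)=O)OC | starting material
20 | (E)-4-[(1S,6R)-2,2,6-trimethyl-7-oxabicyclo[4.1.0]heptan-1-yl]but-3-en-2-one | CC(=O)/C=C/[C@@]12O[C@]1(C)CCCC2(C)C | intermediate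
21 | (1E)-3-methyl-1-[(1S,6R)-2,2,6-trimethyl-7-oxabicyclo[4.1.0]heptan-1-yl]penta-1,4-dien-3-ol (C9' epimers) | C=CC(C)(O)/C=C/[C@@]12O[C@]1(C)CCCC2(C)C | intermediate
22 | diethyl phosphite ester of 21 | C=CC(C)(OP(OCC)OCC)/C=C/[C@@]12O[C@]1(C)CCCC2(C)C | intermediate (not isolated)
23 | diethyl {(2E,4E)-3-methyl-5-[(1S,6R)-2,2,6-trimethyl-7-oxabicyclo[4.1.0]heptan-1-yl]penta-2,4-dien-1-yl}phosphonate | CCOP(=O)(C/C=C(C)/C=C/[C@@]12O[C@]1(C)CCCC2(C)C)OCC | intermediate
24 | diethyl {(2E)-3-[(2S,7aR)-4,4,7a-trimethyl-2,4,5,6,7,7a-hexahydro-1-benzofuran-2-yl]but-2-en-1-yl}phosphonate | CCOP(=O)(C/C=C(\C)[C@@H]1C=C2C(C)(C)CCC[C@@]2(C)O1)OCC | intermediate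
25 | (2E,4E,6E)-2,7-dimethylocta-2,4,6-trienedial | O=C/C(C)=C/C=C/C=C(C)/C=O | starting material
26 | (2E,4E,6E,8E,10E)-2,7-dimethyl-11-[(2S,7aR)-4,4,7a-trimethyl-2,4,5,6,7,7a-hexahydro-1-benzofuran-2-yl]dodeca-2,4,6,8,10-pentaenal | O=C/C(C)=C/C=C/C=C(C)/C=C/C=C(\C)[C@@H]1C=C2C(C)(C)CCC[C@@]2(C)O1 | intermediate
27 | 3-O-tert-butyldimethylsilyl ether of 28 | CC(/C=C/C=C(\C)[C@@H]1C=C2C(C)(C)CCC[C@@]2(C)O1)=C\C=C\C=C(C)\C=C\C=C(/C)[C@@H]1C=C2C(C)(C)C[C@@H](O[Si](C)(C)C(C)(C)C)C[C@]2(C)O1 | intermediate
28 | (all-E,3R,5S,8S,5'R,8'S)-5,8:5',8'-diepoxy-5,8,5',8'-tetrahydro-β,β-caroten-3-ol | CC(/C=C/C=C(\C)[C@@H]1C=C2C(C)(C)CCC[C@@]2(C)O1)=C\C=C\C=C(C)\C=C\C=C(/C)[C@@H]1C=C2C(C)(C)C[C@@H](O)C[C@]2(C)O1 | target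

**Count and risks**

Total steps: 18. Longest linear sequence: 10 steps (steps 1–8, 17, 18; the end A line, steps 9–16, 17, 18, is equally long).

Steps most likely to fail:

1. Step 6 (proposed new method). The C7–O bond may ionize to a free, long-lived allyl cation, so that the oxygen returns to either face of C5 and the configuration at C5 is lost. The acetyl group may also migrate to C7, or a copper enolate of the product may epimerize C8 or move the alkene into conjugation.

2. Step 5. Peroxide addition at the hindered, twisted dienone may be slow or poorly face-selective, and uncatalysed background epoxidation may erode the enantioselectivity. The fallback sets out from 7 and returns at 9. Luche reduction (NaBH4, CeCl3, MeOH) would give the allylic alcohol F1 as C9 epimers. Sharpless epoxidation with kinetic resolution (Ti(O-i-Pr)4, D-(−)-diisopropyl tartrate, 0.6 equiv t-BuOOH, −20 °C) should convert the faster-reacting 9R epimer into the epoxy alcohol F2, which carries the oxirane configuration of 9. Dess–Martin oxidation of F2 gives 9.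

3. Step 15. Under acid mild enough to spare the dienyl phosphonate, ring closure may be kinetically biased toward the trans (8'R) epimer without re-ionization, so that too little cis epimer forms; stronger acid may isomerize C9'=C10' or cause elimination. The fallback sets out from 23 and returns at 26 by postponing the rearrangement to the polyene stage, where 5,6-epoxy polyenes are known to give both C8 epimers with a trace of acid. The anion of 23 (KOt-Bu, THF, −78 °C, aldehyde present) is condensed with excess 25 to the epoxy hexaenal F3. F3 with a trace of HCl in CHCl3 should give 26, which is separated from its 8'R epimer.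

**Further compounds**

F1 | step 5 | (E)-4-[(S)-4-(tert-butyldimethylsilyloxy)-2,6,6-trimethylcyclohex-1-en-1-yl]but-3-en-2-ol (C9 epimers) | CC(O)/C=C/C1=C(C)C[C@H](O[Si](C)(C)C(C)(C)C)CC1(C)C
F2 | step 5 | (R)-1-{3-[(S)-4-(tert-butyldimethylsilyloxy)-2,6,6-trimethylcyclohex-1-en-1-yl]oxiran-2-yl}ethan-1-ol with the oxirane configuration of 9 | C[C@@H](O)[C@H]1O[C@@H]1C1=C(C)C[C@H](O[Si](C)(C)C(C)(C)C)CC1(C)C
F3 | step 15 | (2E,4E,6E,8E,10E,12E)-2,7,11-trimethyl-13-[(1S,6R)-2,2,6-trimethyl-7-oxabicyclo[4.1.0]heptan-1-yl]trideca-2,4,6,8,10,12-hexaenal | O=C/C(C)=C/C=C/C=C(C)/C=C/C=C(C)/C=C/[C@@]12O[C@]1(C)CCCC2(C)C
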